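**Retrosynthetic overview**
- The tetrahydrofuran ring is formed last, by closing the O1–C2 bond of a benzylic triol under acid; the aryl group ends up trans to the neighbouring CH2OH.
- The triol comes from full hydride reduction of a trans α-aroyl-β-benzyl-γ-butyrolactone. This lactone is the first ring formed and serves only as a template that fixes the C3/C4 relationship before it is opened.
- Key disconnection: the C3–C4 bond of the target, a 1,4-dicarbonyl bond in the keto lactone. The enamine α-carbon of 3-(3,4-dimethoxyphenyl)propanal is joined to the α-carbon of ethyl 3,4,5-trimethoxybenzoylacetate, which is used in reversed polarity as its 2-bromo derivative (an enolonium / α-carbonyl radical equivalent) under chiral amine–photoredox catalysis. This step sets the absolute configuration.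
- Ring order: γ-butyrolactone (step 2), opened (step 3), tetrahydrofuran (step 4).

Assumption: ethyl 3-oxo-3-(3,4,5-trimethoxyphenyl)propanoate and 3-(3,4-dimethoxyphenyl)propanal are bought as catalogue chemicals, as is the (2S,5R) imidazolidinone catalyst.

**Route**

Step 1
Reactants: 1 ethyl 3-oxo-3-(3,4,5-trimethoxyphenyl)propanoate
Product: 2 ethyl 2-bromo-3-oxo-3-(3,4,5-trimethoxyphenyl)propanoate (racemic)
Conditions: NBS (1.05 equiv), Mg(ClO4)2 (0.3 equiv), EtOAc, 0 °C → rt
Reagents that add atoms: N-bromosuccinimide, O=C1CCC(=O)N1Br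
Why: Electrophilic α-bromination of an active methylene compound, in which the magnesium-chelated enol of the β-keto ester reacts far faster than the acyl-deactivated trimethoxyarene; the new centre is racemic and is consumed in step 2.

Step 2
Reactants: 2 ethyl 2-bromo-3-oxo-3-(3,4,5-trimethoxyphenyl)propanoate; 3 3-(3,4-dimethoxyphenyl)propanal
Product: 6 (3R,4S)-4-(3,4-dimethoxybenzyl)-3-(3,4,5-trimethoxybenzoyl)dihydrofuran-2(3H)-one, via keto aldehyde 4 (not isolated), via hydroxy keto ester 5 (not isolated)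
Conditions: 3 (1.5 equiv), (2S,5R)-2-tert-butyl-3,5-dimethylimidazolidin-4-one·TfOH (20 mol%), Ru(bpy)3Cl2 (0.5 mol%), 2,6-lutidine (2 equiv), degassed DMF, blue LEDs, 23 °C; then MeOH, NaBH4, −40 °C; then DBU, −40 °C → rt; aq. citric acid
Reagents that add atoms: none
Why: Enantioselective photoredox–enamine α-alkylation of an aldehyde, in which one-electron reduction of 2 gives the electrophilic α-carbonyl radical that adds to the enamine of 3 on the Re face left open by the (2S,5R) catalyst (its C5 methyl blocks the Si face) and so sets the (S) centre bearing the benzyl group; NaBH4 at −40 °C then reduces only the aldehyde, the freed alcohol lactonizes onto the ester with loss of ethanol, and the 1,3-dicarbonyl α-centre equilibrates through its enolate to the trans keto lactone.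

Step 3
Reactants: 6 (3R,4S)-4-(3,4-dimethoxybenzyl)-3-(3,4,5-trimethoxybenzoyl)dihydrofuran-2(3H)-one
Product: 8 (2S,3S)-2-(3,4-dimethoxybenzyl)-3-[hydroxy(3,4,5-trimethoxyphenyl)methyl]butane-1,4-diol (both carbinol epimers), via hydroxy lactone 7 (not isolated)
Conditions: LiBH4 (6 equiv), THF–MeOH (10:1), 0 °C → rt; aq. NH4Cl
Reagents that add atoms: none
Why: Hydride reduction in which LiBH4 first reduces the aryl ketone, removing the enolisable 1,3-dicarbonyl hydrogen and thereby locking the trans ring centre from step 2, and then opens the lactone to the diol; the new carbinol centre forms unselectively and is erased in step 4.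

Step 4
Reactants: 8 (2S,3S)-2-(3,4-dimethoxybenzyl)-3-[hydroxy(3,4,5-trimethoxyphenyl)methyl]butane-1,4-diol
Product: 9 [(2R,3S,4S)-4-(3,4-dimethoxybenzyl)-2-(3,4,5-trimethoxyphenyl)tetrahydrofuran-3-yl]methanol
Conditions: CSA (10 mol%), CH2Cl2 (0.01 M), 0 °C; Et3N quench at full conversion
Reagents that add atoms: none
Why: Acid-catalysed SN1 cyclodehydration (benzylic etherification) in which the 3,4,5-trimethoxybenzylic cation is captured in a five-membered ring closure by the hydroxymethyl on the benzyl-bearing carbon, and the aryl group settles trans to the adjacent CH2OH and away from the benzyl group, which gives (2R) from either carbinol epimer.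

**Compound list**

1 | ethyl 3-oxo-3-(3,4,5-trimethoxyphenyl)propanoate | CCOC(=O)CC(=O)c1cc(OC)c(OC)c(OC)c1 | starting material
2 | ethyl 2-bromo-3-oxo-3-(3,4,5-trimethoxyphenyl)propanoate (racemic) | CCOC(=O)C(Br)C(=O)c1cc(OC)c(OC)c(OC)c1 | intermediate
3 | 3-(3,4-dimethoxyphenyl)propanal | COc1ccc(CCC=O)cc1OC | starting material
4 | ethyl (3S)-4-(3,4-dimethoxyphenyl)-3-formyl-2-(3,4,5-trimethoxybenzoyl)butanoate (both C2 epimers) | CCOC(=O)C(C(=O)c1cc(OC)c(OC)c(OC)c1)[C@@H](C=O)Cc1ccc(OC)c(OC)c1 | intermediate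
5 | ethyl (3S)-4-(3,4-dimethoxyphenyl)-3-(hydroxymethyl)-2-(3,4,5-trimethoxybenzoyl)butanoate (both C2 epimers) | CCOC(=O)C(C(=O)c1cc(OC)c(OC)c(OC)c1)[C@@H](CO)Cc1ccc(OC)c(OC)c1 | intermediate
6 | (3R,4S)-4-(3,4-dimethoxybenzyl)-3-(3,4,5-trimethoxybenzoyl)dihydrofuran-2(3H)-one | COc1ccc(C[C@@H]2COC(=O)[C@H]2C(=O)c3cc(OC)c(OC)c(OC)c3)cc1OC | intermediate
7 | (3R,4S)-4-(3,4-dimethoxybenzyl)-3-[hydroxy(3,4,5-trimethoxyphenyl)methyl]dihydrofuran-2(3H)-one (both carbinol epimers) | COc1ccc(C[C@@H]2COC(=O)[C@H]2C(O)c3cc(OC)c(OC)c(OC)c3)cc1OC | intermediate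
8 | (2S,3S)-2-(3,4-dimethoxybenzyl)-3-[hydroxy(3,4,5-trimethoxyphenyl)methyl]butane-1,4-diol (both carbinol epimers) | COc1ccc(C[C@H](CO)[C@@H](CO)C(O)c2cc(OC)c(OC)c(OC)c2)cc1OC | intermediate
9 | [(2R,3S,4S)-4-(3,4-dimethoxybenzyl)-2-(3,4,5-trimethoxyphenyl)tetrahydrofuran-3-yl]methanol (CNP0107562.1) | COc1ccc(C[C@@H]2CO[C@@H](c3cc(OC)c(OC)c(OC)c3)[C@@H]2CO)cc1OC | target

**Step count**

Total steps: 4. Longest linear sequence: 4 steps (1 → 2 → 6 → 8 → 9); aldehyde 3 enters at step 2.

**Steps most likely to fail, with fallbacks**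

Step 2 (the coupling). The risk is that the doubly activated secondary bromide 2 passes its bromine to the enamine instead of giving the radical, and that the 1,4-keto aldehyde 4 closes to a furan before it is reduced. The fallback sets out from 3 and puts the ester carbon in after the asymmetric step. The same light-driven enamine alkylation is run with bought 2-bromo-1-(3,4,5-trimethoxyphenyl)ethan-1-one, a phenacyl bromide of the partner class that behaves best in this catalysis, and gives (2S)-2-(3,4-dimethoxybenzyl)-4-oxo-4-(3,4,5-trimethoxyphenyl)butanal F1. NaBH4 at −78 °C reduces the aldehyde to (3S)-3-(3,4-dimethoxybenzyl)-4-hydroxy-1-(3,4,5-trimethoxyphenyl)butan-1-one F2. Methyl chloroformate and pyridine give (2S)-2-(3,4-dimethoxybenzyl)-4-oxo-4-(3,4,5-trimethoxyphenyl)butyl methyl carbonate F3. LiN(SiMe3)2 (2.2 equiv, THF, −78 → 0 °C) then closes the lactone by intramolecular Claisen-type C-acylation of the ketone enolate on the carbonate, and the route is rejoined at 6.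

Step 3 (reduction of the keto lactone). The risk is that the enol of 6 ties up hydride, that the minor cis keto lactone is reduced competitively, and that the aldolate of 7 fragments by retro-aldol. The fallback sets out from 6 and separates the stereo-determining reduction from the ring opening. Transfer hydrogenation with RuCl[(R,R)-TsDPEN](p-cymene) in HCO2H/Et3N reduces the ketone with dynamic kinetic resolution of the lactone α-centre and gives, after isolation, (3R,4S)-4-(3,4-dimethoxybenzyl)-3-[(R)-hydroxy(3,4,5-trimethoxyphenyl)methyl]dihydrofuran-2(3H)-one F4. LiAlH4 (THF, 0 °C) then gives (2S,3S)-2-(3,4-dimethoxybenzyl)-3-[(R)-hydroxy(3,4,5-trimethoxyphenyl)methyl]butane-1,4-diol F5. F5 is the (R)-carbinol epimer of 8, so it enters step 4 unchanged and the route is rejoined at 9.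

Step 4 (ring closure). The risk is that the electron-rich dimethoxyphenyl ring traps the benzylic cation in an irreversible six-membered Friedel–Crafts closure, which competes with ether formation. The fallback avoids the cation by making the benzylic oxygen the nucleophile. It sets out from 6 and passes through F4 and F5 of the previous fallback; the (R) carbinol is required here, which is why the (R,R) catalyst is used there. TsCl (2.1 equiv) in pyridine at 0 °C tosylates both primary hydroxyls to give (2S,3S)-2-(3,4-dimethoxybenzyl)-3-[(R)-hydroxy(3,4,5-trimethoxyphenyl)methyl]butane-1,4-diyl bis(4-methylbenzenesulfonate) F6. NaH in THF then lets the benzylic alkoxide displace the tosylate on the benzyl-bearing branch; this five-membered closure is fast, whereas attack on the other tosylate would give an oxetane. The benzylic centre is retained and the product is [(2R,3S,4S)-4-(3,4-dimethoxybenzyl)-2-(3,4,5-trimethoxyphenyl)tetrahydrofuran-3-yl]methyl 4-methylbenzenesulfonate F7. Mg turnings in MeOH cleave the remaining sulfonate at the S–O bond, and the route is rejoined at 9.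

**Further compounds**

F1 | step 2 | (2S)-2-(3,4-dimethoxybenzyl)-4-oxo-4-(3,4,5-trimethoxyphenyl)butanal | O=C[C@@H](Cc1ccc(OC)c(OC)c1)CC(=O)c1cc(OC)c(OC)c(OC)c1
F2 | step 2 | (3S)-3-(3,4-dimethoxybenzyl)-4-hydroxy-1-(3,4,5-trimethoxyphenyl)butan-1-one | OC[C@@H](Cc1ccc(OC)c(OC)c1)CC(=O)c1cc(OC)c(OC)c(OC)c1
F3 | step 2 | (2S)-2-(3,4-dimethoxybenzyl)-4-oxo-4-(3,4,5-trimethoxyphenyl)butyl methyl carbonate | COC(=O)OC[C@@H](Cc1ccc(OC)c(OC)c1)CC(=O)c1cc(OC)c(OC)c(OC)c1
F4 | step 3 | (3R,4S)-4-(3,4-dimethoxybenzyl)-3-[(R)-hydroxy(3,4,5-trimethoxyphenyl)methyl]dihydrofuran-2(3H)-one | COc1ccc(C[C@@H]2COC(=O)[C@H]2[C@@H](O)c3cc(OC)c(OC)c(OC)c3)cc1OC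
F5 | step 3 | (2S,3S)-2-(3,4-dimethoxybenzyl)-3-[(R)-hydroxy(3,4,5-trimethoxyphenyl)methyl]butane-1,4-diol | COc1ccc(C[C@H](CO)[C@@H](CO)[C@@H](O)c2cc(OC)c(OC)c(OC)c2)cc1OC
F6 | step 4 | (2S,3S)-2-(3,4-dimethoxybenzyl)-3-[(R)-hydroxy(3,4,5-trimethoxyphenyl)methyl]butane-1,4-diyl bis(4-methylbenzenesulfonate) | COc1ccc(C[C@H](COS(=O)(=O)c2ccc(C)cc2)[C@@H](COS(=O)(=O)c2ccc(C)cc2)[C@@H](O)c2cc(OC)c(OC)c(OC)c2)cc1OC
F7 | step 4 | [(2R,3S,4S)-4-(3,4-dimethoxybenzyl)-2-(3,4,5-trimethoxyphenyl)tetrahydrofuran-3-yl]methyl 4-methylbenzenesulfonate | COc1ccc(C[C@@H]2CO[C@@H](c3cc(OC)c(OC)c(OC)c3)[C@@H]2COS(=O)(=O)c4ccc(C)cc4)cc1OC
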